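**Plan**
1. Numbering (germacrane): ring carbons C1–C10. C2 is the hemiketal carbon, C5 the ether CH, C6 the lactone CH–O, C7 the CH that carries C11(=C13)–C12, and C8 the tiglate CH. C4=C15 and C10=C14 are the exocyclic methylenes. The enabling feature is the tetrahydrofuran ring O5–C2–C3–C4–C5: C2 bears both OH and O5, so it is the frozen tetrahedral adduct of a C2(=O)–O5 ester with the carbanion C3. C3 is one of the two identical CH2 ends of the allyl unit C3–C4(=C15) that sits on C5.
2. Cuts, in retrosynthetic order: C12–O6 (butyrolactone to a 6,12-diol); C2–C3 (bicyclic hemiketal to the nine-membered lactone O5–C2–C1–C10–C9–C8–C7–C6–C5 with an allylic iodide on C5); C2–O5 (to the seco acid); O8–acyl; C8–C9; C6–C7.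
3. Forward: fragment A (C3–C6, C15), fragment B (C7, C8, C11–C13) and fragment C (C9, C10, C14, C1, C2) are joined by an aldol (C6–C7) and an allylation (C8–C9). The nine-membered lactone closes first. One SmI2-induced bond formation then closes the tetrahydrofuran and the ten-membered carbocycle together. The α-methylene-γ-butyrolactone closes last.
4. Stereochemistry: C5 comes from methyl (R)-glycerate acetonide, C6 and C7 from an auxiliary-controlled syn aldol, C8 from a catalyst-controlled allylation, and C2 from the cis-bridging demand of the bicycle.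

Key step: step 23

Remark: names of 23–42 use the target numbering of the chain C2–C1–C10(=C14)–C9–C8–C7[C11(=C13)–C12]–C6–C5–C4(=C15)–C3. The CIP letter at C7 changes with the ranking of its neighbours, although no bond at C7 is ever broken. TES = triethylsilyl, TBS = tert-butyldimethylsilyl, TBDPS = tert-butyldiphenylsilyl, MNBA = 2-methyl-6-nitrobenzoic anhydride.

**Fragment A (C3–C6, C15)**

Step 1
Reactants: 1 methyl (4R)-2,2-dimethyl-1,3-dioxolane-4-carboxylate
Product: 3 (4S)-2,2-dimethyl-4-[3-(trimethylsilyl)prop-1-en-2-yl]-1,3-dioxolane, via bis(silylmethyl) carbinol 2 (not isolated)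
Conditions: Me3SiCH2MgCl (5 equiv), CeCl3, THF, −78 °C to rt; then SiO2, CH2Cl2, rt
Reagents that add atoms: (trimethylsilyl)methylmagnesium chloride, C[Si](C)(C)C[Mg]Cl
Why: Double addition of the weakly basic organocerium reagent to the ester, followed by Peterson elimination of one β-silyl arm of 2, is the standard ester-to-allylsilane conversion; it brings in C3 and C15 at once and leaves the α-alkoxy centre C5 untouched.

Step 2
Reactants: 3 (4S)-2,2-dimethyl-4-[3-(trimethylsilyl)prop-1-en-2-yl]-1,3-dioxolane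
Product: 5 2-[(4S)-2,2-dimethyl-1,3-dioxolan-4-yl]prop-2-en-1-ol, via epoxysilane 4 (not isolated)
Conditions: mCPBA, CH2Cl2, 0 °C; then MeOH, AcOH (cat.), rt
Reagents that add atoms: 3-chloroperbenzoic acid, O=C(OO)c1cccc(Cl)c1
Why: Epoxidation of the electron-rich allylsilane and desilylative opening of the β-silyl epoxide (a Peterson-type 1,2-elimination) give the allylic alcohol; the allylic transposition is degenerate because both allyl ends are CH2.

Step 3
Reactants: 5 2-[(4S)-2,2-dimethyl-1,3-dioxolan-4-yl]prop-2-en-1-ol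
Product: 6 (4S)-4-(3-chloroprop-1-en-2-yl)-2,2-dimethyl-1,3-dioxolane
Conditions: PPh3, NCS, THF, 0 °C to rt
Reagents that add atoms: N-chlorosuccinimide, O=C1CCC(=O)N1Cl
Why: This Appel-type chlorination replaces the primary allylic hydroxyl under neutral conditions that spare the acetonide, and the SN2 and SN2' paths give the same chloride, which serves as the robust latent form of the iodide.

Step 4
Reactants: 6 (4S)-4-(3-chloroprop-1-en-2-yl)-2,2-dimethyl-1,3-dioxolane
Product: 7 (2S)-3-(chloromethyl)but-3-ene-1,2-diol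
Conditions: 80% aq. AcOH, rt
Reagents that add atoms: none
Why: Mild acid hydrolysis of a terminal acetonide breaks no C–O bond at C5 and is too weakly ionising to solvolyse the primary allylic chloride.

Step 5
Reactants: 7 (2S)-3-(chloromethyl)but-3-ene-1,2-diol
Product: 8 (2S)-3-(chloromethyl)-1,2-bis(triethylsilyloxy)but-3-ene
Conditions: TESCl (2.3 equiv), imidazole, CH2Cl2, 0 °C
Reagents that add atoms: chlorotriethylsilane, CC[Si](Cl)(CC)CC
Why: Routine imidazole-mediated silylation of both hydroxyls is far faster than any etherification of the diol onto the allylic chloride.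

Step 6
Reactants: 8 (2S)-3-(chloromethyl)-1,2-bis(triethylsilyloxy)but-3-ene
Product: 9 (2S)-3-(chloromethyl)-2-(triethylsilyloxy)but-3-enal
Conditions: (COCl)2, DMSO, CH2Cl2, −78 to −40 °C; then Et3N, −78 to 0 °C; used crude
Reagents that add atoms: none
Why: Under Swern conditions the chlorosulfonium salt attacks a primary TES ether and oxidises it directly to the aldehyde while the hindered secondary TES ether survives; cold handling of the crude α-silyloxy β,γ-unsaturated aldehyde protects C5 from epimerisation.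

**Fragment B (C7, C8, C11–C13)**

Step 7
Reactants: 10 2-methylenepropane-1,3-diol
Product: 11 2-{[tert-butyl(diphenyl)silyl]oxymethyl}prop-2-en-1-ol
Conditions: NaH (1 equiv), THF, 0 °C to rt; then TBDPSCl (1 equiv)
Reagents that add atoms: tert-butylchlorodiphenylsilane, CC(C)(C)[Si](Cl)(c1ccccc1)c1ccccc1
Why: Monosilylation of a symmetric diol through its sparingly soluble monosodium alkoxide is a standard desymmetrisation by stoichiometry.

Step 8
Reactants: 11 2-{[tert-butyl(diphenyl)silyl]oxymethyl}prop-2-en-1-ol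
Product: 12 tert-butyl{[2-(chloromethyl)prop-2-en-1-yl]oxy}diphenylsilane
Conditions: PPh3, NCS, THF, 0 °C to rt
Reagents that add atoms: N-chlorosuccinimide, O=C1CCC(=O)N1Cl
Why: Appel-type chlorination of a primary allylic alcohol proceeds under neutral conditions that are harmless to the silyl ether.

Step 9
Reactants: 12 tert-butyl{[2-(chloromethyl)prop-2-en-1-yl]oxy}diphenylsilane
Product: 14 3-{[tert-butyl(diphenyl)silyl]oxymethyl}but-3-enoic acid, via allylmagnesium chloride 13 (not isolated)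
Conditions: Mg (excess), THF, 0 °C, slow addition; CO2, −78 °C to rt; then cold 1 M HCl
Reagents that add atoms: carbon dioxide, O=C=O
Why: In this carboxylation of an allylic Grignard reagent the two CH2 ends of the 2-substituted allyl unit are identical, so only one β,γ-unsaturated acid can form, and slow addition to excess Mg limits Wurtz coupling.

Step 10
Reactants: 14 3-{[tert-butyl(diphenyl)silyl]oxymethyl}but-3-enoic acid; 15 (4S)-4-benzyl-1,3-oxazolidin-2-one
Product: 17 (4S)-4-benzyl-3-(3-{[tert-butyl(diphenyl)silyl]oxymethyl}but-3-enoyl)-1,3-oxazolidin-2-one, via mixed pivalic anhydride 16 (not isolated)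
Conditions: PivCl, Et3N, THF, −20 °C; then LiCl, 15, −20 °C to rt
Reagents that add atoms: none
Why: N-Acylation of the oxazolidinone through the mixed pivalic anhydride with LiCl activation is mild enough to keep the double bond out of conjugation.

**Fragment C (C9, C10, C14, C1, C2)**

Step 11
Reactants: 18 3-methylbut-3-en-1-ol
Product: 20 3-[(tributylstannyl)methyl]but-3-en-1-ol, via dilithio dianion 19 (not isolated)
Conditions: n-BuLi (2.2 equiv), TMEDA, Et2O, 0 °C to rt; Bu3SnCl (1 equiv), −78 °C to rt; then H2O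
Reagents that add atoms: tributyltin chloride, CCCC[Sn](Cl)(CCCC)CCCC
Why: Alkoxide-directed allylic metalation of the methyl group gives the dianion, whose carbanion end is the more reactive site toward one equivalent of the tin chloride.

Step 12
Reactants: 20 3-[(tributylstannyl)methyl]but-3-en-1-ol
Product: 21 triethyl({3-[(tributylstannyl)methyl]but-3-en-1-yl}oxy)silane
Conditions: TESCl, imidazole, CH2Cl2, 0 °C
Reagents that add atoms: chlorotriethylsilane, CC[Si](Cl)(CC)CC
Why: Routine silylation puts O2 under the same labile group as O5, so that both can be freed together later.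

**Assembly**

Step 13
Reactants: 17 (4S)-4-benzyl-3-(3-{[tert-butyl(diphenyl)silyl]oxymethyl}but-3-enoyl)-1,3-oxazolidin-2-one; 9 (2S)-3-(chloromethyl)-2-(triethylsilyloxy)but-3-enal
Product: 23 (4S)-4-benzyl-3-[(2S,3S,4S)-2-(3-{[tert-butyl(diphenyl)silyl]oxy}prop-1-en-2-yl)-5-(chloromethyl)-3-hydroxy-4-(triethylsilyloxy)hex-5-enoyl]-1,3-oxazolidin-2-one, via boron dienolate 22 (not isolated)
Conditions: Bu2BOTf, Et3N, CH2Cl2, −78 to 0 °C; 9, −78 to −10 °C; then pH 7 buffer, MeOH, H2O2, 0 °C
Reagents that add atoms: none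
Why: In this Evans syn aldol the Z-configured boron dienolate reacts at its α-carbon C7 through a closed chair transition state whose enolate face is fixed by the (S)-benzyl auxiliary, so C6 and C7 arise syn and in the required absolute sense even against the modest opposite bias of the α-silyloxy aldehyde.

Step 14
Reactants: 23 syn-aldol imide (5S,6S,7S; 6-OH)
Product: 24 syn-aldol imide (5S,6S,7S): 6-OTBS; 5-OTES; 12-OTBDPS; 3-Cl
Conditions: TBSOTf, 2,6-lutidine, CH2Cl2, −78 to 0 °C
Reagents that add atoms: tert-butyldimethylsilyl triflate, CC(C)(C)[Si](C)(C)OS(=O)(=O)C(F)(F)F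
Why: Silyl triflate with a hindered pyridine silylates the crowded aldol hydroxyl without retro-aldol cleavage or migration of the C11=C13 double bond.

Step 15
Reactants: 24 syn-aldol imide (6-OTBS)
Product: 25 (2R,3S,4S)-2-(3-{[tert-butyl(diphenyl)silyl]oxy}prop-1-en-2-yl)-3-[tert-butyl(dimethyl)silyloxy]-5-(chloromethyl)-4-(triethylsilyloxy)hex-5-en-1-ol
Conditions: LiBH4, MeOH (1 equiv), THF, 0 °C
Reagents that add atoms: none
Why: Reductive removal of the auxiliary with LiBH4 attacks the exocyclic imide carbonyl and, at 0 °C, touches neither the allylic chloride nor the silyl ethers.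

Step 16
Reactants: 25 C8 primary alcohol (5S,6S,7R)
Product: 26 (2S,3S,4S)-2-(3-{[tert-butyl(diphenyl)silyl]oxy}prop-1-en-2-yl)-3-[tert-butyl(dimethyl)silyloxy]-5-(chloromethyl)-4-(triethylsilyloxy)hex-5-enal
Conditions: Dess–Martin periodinane, NaHCO3, CH2Cl2, 0 °C to rt; used at once
Reagents that add atoms: none
Why: The buffered Dess–Martin oxidation is neutral and fast, which is what an α-alkenyl aldehyde needs to keep C7 and the position of the C11=C13 bond intact.

Step 17
Reactants: 26 C8 aldehyde (5S,6S,7S); 21 triethyl({3-[(tributylstannyl)methyl]but-3-en-1-yl}oxy)silane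
Product: 27 open-chain alcohol (5S,6S,7R,8S): 8-OH; 2,5-bis(OTES); 6-OTBS; 12-OTBDPS; 3-Cl
Conditions: (S)-BINOL (20 mol %), Ti(OiPr)4 (10 mol %), 4 Å MS, CH2Cl2, −20 °C; then aq. NaHCO3
Reagents that add atoms: none
Why: In this Keck asymmetric allylation with a 2-substituted allylstannane (SE2' attack, so the stannylmethyl carbon becomes C14) the (S)-BINOL titanium catalyst directs the nucleophile to the aldehyde face that gives 8S, which is also the Felkin–Anh face when the C6 branch is taken as the large group.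

Step 18
Reactants: 27 open-chain alcohol (8-OH); 28 tigloyl chloride, (E)-2-methylbut-2-enoyl chloride
Product: 29 open-chain tiglate (5S,6S,7R,8S): 8-O-tigloyl; 2,5-bis(OTES); 6-OTBS; 12-OTBDPS; 3-Cl
Conditions: pyridine, DMAP (cat.), CH2Cl2, 0 °C to rt
Reagents that add atoms: none
Why: DMAP-catalysed acylation of the only free hydroxyl uses pyridine rather than a trialkylamine, which avoids vinylketene formation and hence deconjugation of the E-configured acyl group.

Step 19
Reactants: 29 open-chain tiglate (2,5-bis(OTES))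
Product: 30 open-chain 2,5-diol (5S,6S,7R,8S): 8-O-tigloyl; 6-OTBS; 12-OTBDPS; 3-Cl
Conditions: PPTS (cat.), MeOH/CH2Cl2, 0 °C
Reagents that add atoms: none
Why: Mild acid methanolysis cleaves both TES ethers far faster than the secondary TBS or the acid-stable TBDPS ether.

Step 20
Reactants: 30 open-chain 2,5-diol
Product: 32 seco acid (5S,6S,7R,8S): C2 carboxylic acid; 5-OH; 8-O-tigloyl; 6-OTBS; 12-OTBDPS; 3-Cl, via hydroxy aldehyde 31 (not isolated)
Conditions: TEMPO (20 mol %), PhI(OAc)2 (2.5 equiv), MeCN/pH 7 buffer, 0 °C to rt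
Reagents that add atoms: water, O
Why: The TEMPO/PhI(OAc)2 oxidation takes the unhindered primary alcohol through the aldehyde hydrate to the acid while the crowded secondary 5-hydroxyl is left alone, and the near-neutral medium keeps C10=C14 out of conjugation.

Step 21
Reactants: 32 seco acid
Product: 34 nine-membered lactone chloride (5S,6S,7R,8S): ring O5–C2–C1–C10–C9–C8–C7–C6–C5; 10-methylene; 8-O-tigloyl; 7-[3-(TBDPS-oxy)prop-1-en-2-yl]; 6-OTBS; 5-(3-chloroprop-1-en-2-yl), via mixed anhydride 33 (not isolated)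
Conditions: MNBA (1.3 equiv), DMAP (3 equiv), CH2Cl2, rt; 32 added by syringe pump (final 2 mM)
Reagents that add atoms: none
Why: In this Shiina macrolactonisation the acyl group of the mixed anhydride is passed by DMAP to the only free hydroxyl O5; the method is established for eight- and nine-membered lactones, and the four contiguous substituents and the sp2 centre C10 reduce the degrees of freedom of the chain.

Step 22
Reactants: 34 nine-membered lactone chloride
Product: 35 nine-membered lactone iodide (5S,6S,7R,8S): as 34 with 5-(3-iodoprop-1-en-2-yl)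
Conditions: NaI, acetone, rt, dark; used at once
Reagents that add atoms: sodium iodide, [Na+].[I-]
Why: The Finkelstein exchange on a primary allylic chloride is driven by precipitation of NaCl and touches nothing else in the molecule.

Step 23
Reactants: 35 nine-membered lactone iodide
Product: 38 bridged hemiketal (2S,5S,6S,7R,8S): 11-oxabicyclo[6.2.1]undecane core (carbocycle C1–C10 bridged by O5 between C2 and C5); 2-OH; 4- and 10-methylene; 8-O-tigloyl; 6-OTBS; 7-[3-(TBDPS-oxy)prop-1-en-2-yl], via allylsamarium diiodide 36 (not isolated), via samarium hemiketal alkoxide 37 (not isolated)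
Conditions: SmI2 (2.5 equiv, 0.1 M in THF), THF, −78 °C; 35 added slowly (final 5 mM); to −20 °C; then pH 7 buffer
Reagents that add atoms: none
Why: Two single-electron transfers from divalent samarium convert the allylic iodide into allylsamarium 36, whose CH2 ends C3 and C15 are interchangeable, so addition of either end to the lactone carbonyl C2 gives the same constitution. The closest known reaction type is the SmI2-promoted Barbier-type intramolecular nucleophilic acyl substitution of iodoalkyl esters and lactones, which stops at the hydroxy ketone or cyclic hemiketal. The tetrahydrofuran (O5, C2, C3, C4, C5) closes in a 5-exo-trig mode, and because C2 stays bonded to C1 the same C2–C3 bond completes the ten-membered carbocycle C1–C10, the atoms of the former lactone ring becoming the long bridge of the bicycle. The one new stereocentre, C2, is dictated by C5, since a six-atom bridge can span a tetrahydrofuran only cis, which puts C1 and C6 on the same face and gives 2S. The step needs reduction of the iodide before the tiglate and attack at C2 rather than at the tiglate carbonyl; the first follows from the much faster reduction of an allylic iodide in plain THF at low temperature without HMPA or a proton source, and the second from a five-membered against an eight-membered transition state. A second addition is impossible because the trivalent samarium alkoxide 37 already is the product hemiketal and no further nucleophile is present, and slow addition of 35 into excess SmI2 at high dilution suppresses allyl radical dimerisation.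

Step 24
Reactants: 38 bridged hemiketal (6-OTBS; 12-OTBDPS)
Product: 39 bridged hemiketal triol (2S,5S,6S,7S,8S): 2-OH; 6-OH; 12-OH; 8-O-tigloyl
Conditions: HF·pyridine, pyridine, THF, 0 °C to rt
Reagents that add atoms: none
Why: Pyridine-buffered fluoride desilylation removes both remaining silyl groups in one operation, without the base that could shift the β,γ double bonds and without the strong acid that could ionise the hemiketal.

Step 25
Reactants: 39 bridged hemiketal triol
Product: 42 target CNP0307443.2 (2S,5S,6S,7R,8S), via enal 40 (not isolated), via lactol 41 (not isolated)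
Conditions: MnO2 (excess), CH2Cl2, rt
Reagents that add atoms: none
Why: In this oxidative lactonisation of a 2-methylene-1,4-diol, MnO2 oxidises only the primary allylic alcohol to the enal, the 6-hydroxyl closes onto it, and the lactol is oxidised again to the α-methylene-γ-butyrolactone; the tertiary hemiketal hydroxyl is inert, and the trans ring fusion follows from the fixed C6 and C7 centres.

**Compound list**
1 | methyl (4R)-2,2-dimethyl-1,3-dioxolane-4-carboxylate | COC(=O)[C@H]1COC(C)(C)O1 | starting material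
2 | 2-[(4R)-2,2-dimethyl-1,3-dioxolan-4-yl]-1,3-bis(trimethylsilyl)propan-2-ol (bis(silylmethyl) carbinol) | C[Si](C)(C)CC(O)(C[Si](C)(C)C)[C@H]1COC(C)(C)O1 | intermediate
3 | (4S)-2,2-dimethyl-4-[3-(trimethylsilyl)prop-1-en-2-yl]-1,3-dioxolane | C=C(C[Si](C)(C)C)[C@H]1COC(C)(C)O1 | intermediate
4 | (4R)-2,2-dimethyl-4-{2-[(trimethylsilyl)methyl]oxiran-2-yl}-1,3-dioxolane (epoxysilane, both epoxide epimers) | C[Si](C)(C)CC1(CO1)[C@H]2COC(C)(C)O2 | intermediate
5 | 2-[(4S)-2,2-dimethyl-1,3-dioxolan-4-yl]prop-2-en-1-ol | OCC(=C)[C@H]1COC(C)(C)O1 | intermediate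
6 | (4S)-4-(3-chloroprop-1-en-2-yl)-2,2-dimethyl-1,3-dioxolane | ClCC(=C)[C@H]1COC(C)(C)O1 | intermediate
7 | (2S)-3-(chloromethyl)but-3-ene-1,2-diol | OC[C@@H](O)C(=C)CCl | intermediate
8 | (2S)-3-(chloromethyl)-1,2-bis(triethylsilyloxy)but-3-ene | CC[Si](CC)(CC)OC[C@@H](O[Si](CC)(CC)CC)C(=C)CCl | intermediate
9 | (2S)-3-(chloromethyl)-2-(triethylsilyloxy)but-3-enal | O=C[C@@H](O[Si](CC)(CC)CC)C(=C)CCl | intermediate
10 | 2-methylenepropane-1,3-diol | C=C(CO)CO | starting material
11 | 2-{[tert-butyl(diphenyl)silyl]oxymethyl}prop-2-en-1-ol | C=C(CO)CO[Si](c1ccccc1)(c1ccccc1)C(C)(C)C | intermediate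
12 | tert-butyl{[2-(chloromethyl)prop-2-en-1-yl]oxy}diphenylsilane | C=C(CCl)CO[Si](c1ccccc1)(c1ccccc1)C(C)(C)C | intermediate
13 | allylmagnesium chloride derived from 12 | C=C(C[Mg]Cl)CO[Si](c1ccccc1)(c1ccccc1)C(C)(C)C | intermediate
14 | 3-{[tert-butyl(diphenyl)silyl]oxymethyl}but-3-enoic acid | C=C(CC(=O)O)CO[Si](c1ccccc1)(c1ccccc1)C(C)(C)C | intermediate
15 | (4S)-4-benzyl-1,3-oxazolidin-2-one | O=C1N[C@@H](Cc2ccccc2)CO1 | starting material
16 | mixed pivalic anhydride of 14 | C=C(CC(=O)OC(=O)C(C)(C)C)CO[Si](c1ccccc1)(c1ccccc1)C(C)(C)C | intermediate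
17 | (4S)-4-benzyl-3-(3-{[tert-butyl(diphenyl)silyl]oxymethyl}but-3-enoyl)-1,3-oxazolidin-2-one | C=C(CO[Si](c1ccccc1)(c1ccccc1)C(C)(C)C)CC(=O)N1C(=O)OC[C@@H]1Cc1ccccc1 | intermediate
18 | 3-methylbut-3-en-1-ol | C=C(C)CCO | starting material
19 | dilithio dianion of 18 | [Li]CC(=C)CCO[Li] | intermediate
20 | 3-[(tributylstannyl)methyl]but-3-en-1-ol | C=C(CCO)C[Sn](CCCC)(CCCC)CCCC | intermediate
21 | triethyl({3-[(tributylstannyl)methyl]but-3-en-1-yl}oxy)silane | C=C(CCO[Si](CC)(CC)CC)C[Sn](CCCC)(CCCC)CCCC | intermediate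
22 | (Z)-dibutylboron dienolate of 17 | CCCCB(CCCC)O/C(=C\C(=C)CO[Si](c1ccccc1)(c1ccccc1)C(C)(C)C)N1C(=O)OC[C@@H]1Cc1ccccc1 | intermediate
23 | syn-aldol imide (5S,6S,7S): (4S)-4-benzyl-3-[(2S,3S,4S)-2-(3-{[tert-butyl(diphenyl)silyl]oxy}prop-1-en-2-yl)-5-(chloromethyl)-3-hydroxy-4-(triethylsilyloxy)hex-5-enoyl]-1,3-oxazolidin-2-one | O=C(N1C(=O)OC[C@@H]1Cc1ccccc1)[C@@H](C(=C)CO[Si](c1ccccc1)(c1ccccc1)C(C)(C)C)[C@H](O)[C@@H](O[Si](CC)(CC)CC)C(=C)CCl | intermediate
24 | syn-aldol imide (5S,6S,7S): 6-OTBS; 5-OTES; 12-OTBDPS; 3-Cl | O=C(N1C(=O)OC[C@@H]1Cc1ccccc1)[C@@H](C(=C)CO[Si](c1ccccc1)(c1ccccc1)C(C)(C)C)[C@H](O[Si](C)(C)C(C)(C)C)[C@@H](O[Si](CC)(CC)CC)C(=C)CCl | intermediate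
25 | C8 primary alcohol (5S,6S,7R): (2R,3S,4S)-2-(3-{[tert-butyl(diphenyl)silyl]oxy}prop-1-en-2-yl)-3-[tert-butyl(dimethyl)silyloxy]-5-(chloromethyl)-4-(triethylsilyloxy)hex-5-en-1-ol | OC[C@@H](C(=C)CO[Si](c1ccccc1)(c1ccccc1)C(C)(C)C)[C@H](O[Si](C)(C)C(C)(C)C)[C@@H](O[Si](CC)(CC)CC)C(=C)CCl | intermediate
26 | C8 aldehyde (5S,6S,7S): (2S,3S,4S)-2-(3-{[tert-butyl(diphenyl)silyl]oxy}prop-1-en-2-yl)-3-[tert-butyl(dimethyl)silyloxy]-5-(chloromethyl)-4-(triethylsilyloxy)hex-5-enal | O=C[C@@H](C(=C)CO[Si](c1ccccc1)(c1ccccc1)C(C)(C)C)[C@H](O[Si](C)(C)C(C)(C)C)[C@@H](O[Si](CC)(CC)CC)C(=C)CCl | intermediate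
27 | open-chain alcohol (5S,6S,7R,8S): 8-OH; 2,5-bis(OTES); 6-OTBS; 12-OTBDPS; 3-Cl | CC[Si](CC)(CC)OCCC(=C)C[C@H](O)[C@@H](C(=C)CO[Si](c1ccccc1)(c1ccccc1)C(C)(C)C)[C@H](O[Si](C)(C)C(C)(C)C)[C@@H](O[Si](CC)(CC)CC)C(=C)CCl | intermediate
28 | tigloyl chloride, (E)-2-methylbut-2-enoyl chloride | C/C=C(\C)C(=O)Cl | starting material
29 | open-chain tiglate (5S,6S,7R,8S): 8-O-tigloyl; 2,5-bis(OTES); 6-OTBS; 12-OTBDPS; 3-Cl | CC[Si](CC)(CC)OCCC(=C)C[C@H](OC(=O)/C(C)=C/C)[C@@H](C(=C)CO[Si](c1ccccc1)(c1ccccc1)C(C)(C)C)[C@H](O[Si](C)(C)C(C)(C)C)[C@@H](O[Si](CC)(CC)CC)C(=C)CCl | intermediate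
30 | open-chain 2,5-diol (5S,6S,7R,8S): 8-O-tigloyl; 6-OTBS; 12-OTBDPS; 3-Cl | OCCC(=C)C[C@H](OC(=O)/C(C)=C/C)[C@@H](C(=C)CO[Si](c1ccccc1)(c1ccccc1)C(C)(C)C)[C@H](O[Si](C)(C)C(C)(C)C)[C@@H](O)C(=C)CCl | intermediate
31 | hydroxy aldehyde (5S,6S,7R,8S): C2 aldehyde; 5-OH; otherwise as 30 | O=CCC(=C)C[C@H](OC(=O)/C(C)=C/C)[C@@H](C(=C)CO[Si](c1ccccc1)(c1ccccc1)C(C)(C)C)[C@H](O[Si](C)(C)C(C)(C)C)[C@@H](O)C(=C)CCl | intermediate
32 | seco acid (5S,6S,7R,8S): C2 carboxylic acid; 5-OH; 8-O-tigloyl; 6-OTBS; 12-OTBDPS; 3-Cl | OC(=O)CC(=C)C[C@H](OC(=O)/C(C)=C/C)[C@@H](C(=C)CO[Si](c1ccccc1)(c1ccccc1)C(C)(C)C)[C@H](O[Si](C)(C)C(C)(C)C)[C@@H](O)C(=C)CCl | intermediate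
33 | mixed anhydride of 32 and 2-methyl-6-nitrobenzoic acid | Cc1cccc([N+](=O)[O-])c1C(=O)OC(=O)CC(=C)C[C@H](OC(=O)/C(C)=C/C)[C@@H](C(=C)CO[Si](c1ccccc1)(c1ccccc1)C(C)(C)C)[C@H](O[Si](C)(C)C(C)(C)C)[C@@H](O)C(=C)CCl | intermediate
34 | nine-membered lactone chloride (5S,6S,7R,8S): ring O5–C2–C1–C10–C9–C8–C7–C6–C5; 10-methylene; 8-O-tigloyl; 7-[3-(TBDPS-oxy)prop-1-en-2-yl]; 6-OTBS; 5-(3-chloroprop-1-en-2-yl) | O=C1CC(=C)C[C@H](OC(=O)/C(C)=C/C)[C@@H](C(=C)CO[Si](c2ccccc2)(c2ccccc2)C(C)(C)C)[C@H](O[Si](C)(C)C(C)(C)C)[C@H](C(=C)CCl)O1 | intermediate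
35 | nine-membered lactone iodide (5S,6S,7R,8S): as 34 with 5-(3-iodoprop-1-en-2-yl) | O=C1CC(=C)C[C@H](OC(=O)/C(C)=C/C)[C@@H](C(=C)CO[Si](c2ccccc2)(c2ccccc2)C(C)(C)C)[C@H](O[Si](C)(C)C(C)(C)C)[C@H](C(=C)CI)O1 | intermediate
36 | allylsamarium diiodide derived from 35 | O=C1CC(=C)C[C@H](OC(=O)/C(C)=C/C)[C@@H](C(=C)CO[Si](c2ccccc2)(c2ccccc2)C(C)(C)C)[C@H](O[Si](C)(C)C(C)(C)C)[C@H](C(=C)C[Sm](I)I)O1 | intermediate
37 | samarium hemiketal alkoxide (O-SmI2 derivative of 38) | C=C1C[C@H](OC(=O)/C(C)=C/C)[C@@H](C(=C)CO[Si](c3ccccc3)(c3ccccc3)C(C)(C)C)[C@H](O[Si](C)(C)C(C)(C)C)[C@H]2O[C@@](O[Sm](I)I)(C1)CC2=C | intermediate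
38 | bridged hemiketal (2S,5S,6S,7R,8S): 11-oxabicyclo[6.2.1]undecane core; 2-OH; 4- and 10-methylene; 8-O-tigloyl; 6-OTBS; 7-[3-(TBDPS-oxy)prop-1-en-2-yl] | C=C1C[C@H](OC(=O)/C(C)=C/C)[C@@H](C(=C)CO[Si](c3ccccc3)(c3ccccc3)C(C)(C)C)[C@H](O[Si](C)(C)C(C)(C)C)[C@H]2O[C@@](O)(C1)CC2=C | intermediate
39 | bridged hemiketal triol (2S,5S,6S,7S,8S): 2-OH; 6-OH; 12-OH; 8-O-tigloyl | C=C1C[C@H](OC(=O)/C(C)=C/C)[C@@H](C(=C)CO)[C@H](O)[C@H]2O[C@@](O)(C1)CC2=C | intermediate
40 | enal (2S,5S,6S,7S,8S): C12 aldehyde; 6-OH | C=C1C[C@H](OC(=O)/C(C)=C/C)[C@@H](C(=C)C=O)[C@H](O)[C@H]2O[C@@](O)(C1)CC2=C | intermediate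
41 | lactol (2S,5S,6S,7R,8S; C12 epimers) | C=C1C[C@H](OC(=O)/C(C)=C/C)[C@H]2C(=C)C(O)O[C@@H]2[C@H]2O[C@@](O)(C1)CC2=C | intermediate
42 | CNP0307443.2 (2S,5S,6S,7R,8S) | C=C1C[C@H](OC(=O)/C(C)=C/C)[C@H]2C(=C)C(=O)O[C@@H]2[C@H]2O[C@@](O)(C1)CC2=C | target

**Totals**
Total step count: 25.
Longest linear sequence: 19 steps (steps 1–6, then 13–25).

**Steps most likely to fail**

1. Step 23 (SmI2 acyl transfer).
- What may go wrong: the allyl radical may dimerise. The allylsamarium may be protonated, for instance by the acidic C1 methylene of the β,γ-unsaturated lactone, faster than it reaches C2. Prolonged contact with SmI2 may begin to reduce the tiglate.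
- Fallback: form the same C2–C3 bond at the aldehyde oxidation level with chromium. It sets out from 29. Swern conditions oxidise the primary TES ether directly, O5 staying silylated, to the C2 aldehyde F1. CrCl2 with NaI in THF/DMF at high dilution closes the ten-membered ring by a Nozaki–Hiyama allylation of the aldehyde with the C3 allylic chloride, giving the cyclodecane carbinol F2 (either C2 epimer serves). Dess–Martin periodinane gives the ketone F3. PPTS in MeOH frees O5, which adds across the ring to C2, and the route is rejoined at 38.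

2. Step 21 (nine-membered lactonisation).
- What may go wrong: oligomerisation may outrun ring closure. The activated acyl group may also lose its β,γ double bond to conjugation under DMAP.
- Fallback: give up the lactone and close the carbocycle directly. It sets out from 30. TEMPO/PhI(OAc)2 in dry CH2Cl2 stops at hydroxy aldehyde 31, which is now isolated. CrCl2 with NaI at high dilution, which tolerates the free hydroxyl, joins C3 to C2 and gives the carbocyclic 2,5-diol F4. One equivalent of Dess–Martin periodinane should oxidise the unhindered C2 carbinol first, and the ketone is at once captured by O5 as the hemiketal, which shields C5. The route is rejoined at 38.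

3. Step 17 (allylation at C8).
- What may go wrong: facial selectivity may be poor if the catalyst cannot override the bias of the 6-silyloxy group toward the 6,8-anti alcohol, and turnover on the hindered aldehyde may be slow.
- Fallback: set C8 by inversion instead of by addition. It sets out from 26. The allylation with 21 is run with (R)-BINOL/Ti(OiPr)4, so that catalyst and substrate bias cooperate, to give the (8R)-alcohol F5. A Mitsunobu esterification with tiglic acid (PPh3, DIAD, toluene) installs the ester with inversion, and the route is rejoined at 29.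

**Further compounds**
F1 | step 23 | open-chain C2 aldehyde (5S,6S,7R,8S): 5-OTES; 6-OTBS; 8-O-tigloyl; 12-OTBDPS; 3-Cl | O=CCC(=C)C[C@H](OC(=O)/C(C)=C/C)[C@@H](C(=C)CO[Si](c1ccccc1)(c1ccccc1)C(C)(C)C)[C@H](O[Si](C)(C)C(C)(C)C)[C@@H](O[Si](CC)(CC)CC)C(=C)CCl
F2 | step 23 | cyclodecane carbinol (5S,6S,7R,8S; C2 epimers): 2-OH; 5-OTES; 6-OTBS; 8-O-tigloyl; 12-OTBDPS; 4- and 10-methylene | OC1CC(=C)C[C@H](OC(=O)/C(C)=C/C)[C@@H](C(=C)CO[Si](c2ccccc2)(c2ccccc2)C(C)(C)C)[C@H](O[Si](C)(C)C(C)(C)C)[C@@H](O[Si](CC)(CC)CC)C(=C)C1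
F3 | step 23 | cyclodecanone (5S,6S,7R,8S): C2 ketone; 5-OTES; otherwise as F2 | O=C1CC(=C)C[C@H](OC(=O)/C(C)=C/C)[C@@H](C(=C)CO[Si](c2ccccc2)(c2ccccc2)C(C)(C)C)[C@H](O[Si](C)(C)C(C)(C)C)[C@@H](O[Si](CC)(CC)CC)C(=C)C1
F4 | step 21 | carbocyclic 2,5-diol (5S,6S,7R,8S; C2 epimers): 6-OTBS; 8-O-tigloyl; 12-OTBDPS; 4- and 10-methylene | OC1CC(=C)C[C@H](OC(=O)/C(C)=C/C)[C@@H](C(=C)CO[Si](c2ccccc2)(c2ccccc2)C(C)(C)C)[C@H](O[Si](C)(C)C(C)(C)C)[C@@H](O)C(=C)C1
F5 | step 17 | open-chain (8R)-alcohol (5S,6S,7R,8R), the 8-epimer of 27 | CC[Si](CC)(CC)OCCC(=C)C[C@@H](O)[C@@H](C(=C)CO[Si](c1ccccc1)(c1ccccc1)C(C)(C)C)[C@H](O[Si](C)(C)C(C)(C)C)[C@@H](O[Si](CC)(CC)CC)C(=C)CCl
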